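The synthesis rests on cutting the aryl ketone bond between C5 of ring A and the chalcone carbonyl. Before the dihydrofuran ring is closed, ring A is a 2-substituted resorcinol in which C5 and C7, and likewise O4 and O1, are equivalent, so a single iodine is placed without regiochemical choice. The key step joins three components in one operation: the iodoarene that already carries C2 and C3 as a threo epoxy alcohol, carbon monoxide and a 4-silyloxystyrene, in a palladium-catalysed carbonylative Heck reaction that delivers the whole (E)-chalcone. The new carbonyl then ties up O4, so fluoride unmasking lets only the para oxygen O1 open the epoxide and close the ring.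

Key step: step 5

Remark on the chemistry: the target is read as the (2S,3S) isomer, with the C2 side chain and the C3 hydroxyl trans. Benzofuran numbering (O1, C2, C3, C3a, C4 to C7, C7a; O4 is the oxygen on C4) is kept for the open-chain precursors; ring A is the benzene ring of the benzofuran and ring B the 4-hydroxyphenyl ring.
Assumption: tert-butyldimethyl(4-vinylphenoxy)silane 6 is taken as a commercial monomer.

Step 1
Reactants: 1 2,6-dihydroxybenzaldehyde
Product: 2 2,6-dihydroxy-3-iodobenzaldehyde
Conditions: NIS (1.0 equiv), MeCN, 0 °C to rt
Reagents that add atoms: N-iodosuccinimide, O=C1CCC(=O)N1I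
Why: Electrophilic aromatic iodination in which the two activated positions of 1 (each ortho to one OH, para to the other, meta to CHO) are equivalent by symmetry and the third free position is unactivated, so one equivalent of NIS can give only one monoiodide.

Step 2
Reactants: 2 2,6-dihydroxy-3-iodobenzaldehyde
Product: 3 2,6-bis(tert-butyldimethylsilyloxy)-3-iodobenzaldehyde
Conditions: TBSCl (2.5 equiv), imidazole, DMF, rt
Reagents that add atoms: tert-butyldimethylsilyl chloride, CC(C)(C)[Si](C)(C)Cl
Why: Standard imidazole-promoted silylation of phenols, which installs fluoride-labile groups that should survive the organozinc, peracid and palladium steps.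

Step 3
Reactants: 3 2,6-bis(tert-butyldimethylsilyloxy)-3-iodobenzaldehyde
Product: 4 (R)-1-[2,6-bis(tert-butyldimethylsilyloxy)-3-iodophenyl]-3-methylbut-2-en-1-ol
Conditions: 2-methyl-1-propenylmagnesium bromide and ZnCl2 (2:1, magnesium salts precipitated with 1,4-dioxane and removed), (+)-MIB (10 mol %), toluene, -10 °C; then water at pH 7
Reagents that add atoms: 2-methyl-1-propenylmagnesium bromide, CC(C)=C[Mg]Br
Why: Catalytic asymmetric alkenylzinc addition to an aromatic aldehyde with an amino alcohol ligand, in which the zinc complex of (+)-MIB should deliver the alkenyl group to the Re face and set C3 as R, while the aryl iodide and the silyl ethers are inert to diorganozinc.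

Step 4
Reactants: 4 (R)-allylic alcohol
Product: 5 (S)-[2,6-bis(tert-butyldimethylsilyloxy)-3-iodophenyl][(R)-3,3-dimethyloxiran-2-yl]methanol (threo epoxy alcohol)
Conditions: mCPBA, CH2Cl2/aq. pH 8 phosphate buffer, 0 °C
Reagents that add atoms: 3-chloroperoxybenzoic acid, O=C(OO)c1cccc(Cl)c1
Why: Hydroxyl-directed peracid epoxidation under A(1,3) strain control, in which the methyl group cis to C3 holds the C3–H in the alkene plane so that the hydrogen-bonded peracid attacks the face bearing OH and remote from the bulky arene, which should give the threo isomer and set C2 as R (C3 is unchanged in space and becomes S only by priority).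

Step 5
Reactants: 5 threo epoxy alcohol iodide; 6 tert-butyldimethyl(4-vinylphenoxy)silane
Product: 7 (E)-1-{2,4-bis(tert-butyldimethylsilyloxy)-3-[(S)-[(R)-3,3-dimethyloxiran-2-yl](hydroxy)methyl]phenyl}-3-[4-(tert-butyldimethylsilyloxy)phenyl]prop-2-en-1-one
Conditions: [(cinnamyl)PdCl]2 (2.5 mol %), di(1-adamantyl)-n-butylphosphine (10 mol %), Cy2NMe (2 equiv), CO (5 bar), 6 (3 equiv), 1,4-dioxane, 80 °C
Reagents that add atoms: carbon monoxide, [C-]#[O+]
Why: This is a carbonylative Heck reaction, the known three-component route from aryl iodides, CO and styrenes to chalcones: zerovalent palladium inserts into the C5–I bond of 5, CO binds, and migratory insertion gives the aroylpalladium species, which is where the C5–C(=O) bond forms. The aroyl group then adds to the unsubstituted carbon of styrene 6 (benzylic palladium favoured) and syn β-hydride elimination releases the enone, the amine taking up HI. No ring is closed and no stereocentre is made, C2 and C3 are spectators, and the only new stereo-element, the E alkene, follows from the syn-insertion/syn-elimination geometry. Site selectivity is fixed by the single C–I bond, which the symmetry of 1 placed at C5. Carbonylation must outrun direct arylation of the styrene, which is favoured by the ortho silyloxy group and the electron-rich ring (slow alkene insertion of a hindered arylpalladium, fast CO insertion) and by CO pressure. The free C3–OH must not capture the aroylpalladium: it cannot reach C5 within the molecule (meta relationship), it is shielded by the doubly ortho-substituted arene and the epoxide, and 6 is used in excess.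

Step 6
Reactants: 7 tris-silylated epoxy chalcone
Product: 9 brosimacutin G, via triphenol epoxy alcohol 8 (not isolated)
Conditions: TBAF (3.5 equiv), THF, 0 °C; then pH 7 buffer
Reagents that add atoms: none
Why: Fluoride desilylation followed by base-induced 5-exo-tet epoxide opening, in which the phenoxide para to the new ketone (more acidic, and freed from the less hindered silyl ether) attacks the secondary epoxide carbon C2 with inversion (R to S) to give the trans-(2S,3S) dihydrofuran and the tertiary alcohol, while the oxygen next to the ketone is held by the carbonyl and ends as the chelated C4–OH.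

Compound list
1 | 2,6-dihydroxybenzaldehyde | O=Cc1c(O)cccc1O | starting material
2 | 2,6-dihydroxy-3-iodobenzaldehyde | O=Cc1c(O)ccc(I)c1O | intermediate
3 | 2,6-bis(tert-butyldimethylsilyloxy)-3-iodobenzaldehyde | O=Cc1c(O[Si](C)(C)C(C)(C)C)ccc(I)c1O[Si](C)(C)C(C)(C)C | intermediate
4 | (R)-1-[2,6-bis(tert-butyldimethylsilyloxy)-3-iodophenyl]-3-methylbut-2-en-1-ol | O[C@@H](c1c(O[Si](C)(C)C(C)(C)C)ccc(I)c1O[Si](C)(C)C(C)(C)C)C=C(C)C | intermediate
5 | (S)-[2,6-bis(tert-butyldimethylsilyloxy)-3-iodophenyl][(R)-3,3-dimethyloxiran-2-yl]methanol | O[C@@H](c1c(O[Si](C)(C)C(C)(C)C)ccc(I)c1O[Si](C)(C)C(C)(C)C)[C@H]2OC2(C)C | intermediate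
6 | tert-butyldimethyl(4-vinylphenoxy)silane | C=Cc1ccc(O[Si](C)(C)C(C)(C)C)cc1 | starting material
7 | (E)-1-{2,4-bis(tert-butyldimethylsilyloxy)-3-[(S)-[(R)-3,3-dimethyloxiran-2-yl](hydroxy)methyl]phenyl}-3-[4-(tert-butyldimethylsilyloxy)phenyl]prop-2-en-1-one | O[C@@H](c1c(O[Si](C)(C)C(C)(C)C)ccc(C(=O)/C=C/c2ccc(O[Si](C)(C)C(C)(C)C)cc2)c1O[Si](C)(C)C(C)(C)C)[C@H]3OC3(C)C | intermediate
8 | (E)-1-{2,4-dihydroxy-3-[(S)-[(R)-3,3-dimethyloxiran-2-yl](hydroxy)methyl]phenyl}-3-(4-hydroxyphenyl)prop-2-en-1-one | O[C@@H](c1c(O)ccc(C(=O)/C=C/c2ccc(O)cc2)c1O)[C@H]3OC3(C)C | intermediate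
9 | brosimacutin G, (E)-1-[(2S,3S)-3,4-dihydroxy-2-(2-hydroxypropan-2-yl)-2,3-dihydrobenzofuran-5-yl]-3-(4-hydroxyphenyl)prop-2-en-1-one | CC(C)(O)[C@H]1Oc2ccc(C(=O)/C=C/c3ccc(O)cc3)c(O)c2[C@@H]1O | target

Total steps: 6. Longest linear sequence: 6 steps (1 to 9).

Steps most likely to fail

Step 5.
- **What may go wrong:**
  - The styrene may be arylated directly, without CO uptake.
  - The free C3 hydroxyl of a second molecule may capture the aroylpalladium intermediate.
  - At 80 °C with amine, a silyl group may migrate from a phenol oxygen to the C3 oxygen, causing premature ring closure.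
- **Fallback:** The three-component coupling is replaced by a two-component acyl transfer to an arylmagnesium. Setting out from 5, the C3 hydroxyl is capped (TESCl, imidazole, CH2Cl2) to give the C3 triethylsilyl ether F1. Styrene 6 is converted by cross-metathesis with N-methoxy-N-methylacrylamide (second-generation Hoveyda–Grubbs catalyst, CH2Cl2, 40 °C) into the (E)-Weinreb amide F2. Iodine–magnesium exchange on F1 (i-PrMgCl·LiCl, THF, -30 °C) followed by addition of F2 should give the tetrasilylated chalcone F3. Under the conditions of step 6, with one more equivalent of TBAF, F3 loses all four silyl groups and comes back to the route at 9.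

Step 3.
- **What may go wrong:** Catalysed addition to the doubly ortho-substituted aldehyde may be slow. The uncatalysed background would then compete and erode the enantioselectivity.
- **Fallback:** C3 is set by reduction instead of by C–C bond formation. Setting out from 3, direct addition of 2-methyl-1-propenylmagnesium bromide (THF, -78 °C) gives the racemic allylic alcohol F4. Oxidation with MnO2 (CH2Cl2, rt) gives the aryl alkenyl ketone F5. Corey–Bakshi–Shibata reduction follows, with (S)-Me-CBS oxazaborolidine and catecholborane in toluene at -78 °C. With the twisted, doubly ortho-substituted arene acting as the large group, this should give the R alcohol and come back to the route at 4.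

Step 6.
- **What may go wrong:**
  - Once the oxygen next to the carbonyl is freed as an unchelated ammonium phenoxide, it may compete for the epoxide.
  - The same oxygen may add to the enone and close a flavanone.
- **Fallback:** Regiocontrol is enforced by a protecting group instead of by acidity. Setting out from 7, methanolysis with catalytic K2CO3 in MeOH at -20 °C should cleave only the two unhindered aryl silyl ethers. The para phenoxide then closes the ring while the oxygen next to the carbonyl is still silylated, giving the 4-O-silyl ether of the target F6. Its last silyl group is removed under non-basic conditions (Et3N·3HF, MeCN, 0 °C), and the sequence comes back to the route at 9.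

Further compounds
F1 | step 5 | triethylsilyl ether of 5 at the C3 oxygen | CC[Si](CC)(CC)O[C@@H](c1c(O[Si](C)(C)C(C)(C)C)ccc(I)c1O[Si](C)(C)C(C)(C)C)[C@H]2OC2(C)C
F2 | step 5 | (E)-3-[4-(tert-butyldimethylsilyloxy)phenyl]-N-methoxy-N-methylacrylamide | CON(C)C(=O)/C=C/c1ccc(O[Si](C)(C)C(C)(C)C)cc1
F3 | step 5 | triethylsilyl ether of 7 at the C3 oxygen | CC[Si](CC)(CC)O[C@@H](c1c(O[Si](C)(C)C(C)(C)C)ccc(C(=O)/C=C/c2ccc(O[Si](C)(C)C(C)(C)C)cc2)c1O[Si](C)(C)C(C)(C)C)[C@H]3OC3(C)C
F4 | step 3 | racemic 1-[2,6-bis(tert-butyldimethylsilyloxy)-3-iodophenyl]-3-methylbut-2-en-1-ol | OC(c1c(O[Si](C)(C)C(C)(C)C)ccc(I)c1O[Si](C)(C)C(C)(C)C)C=C(C)C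
F5 | step 3 | 1-[2,6-bis(tert-butyldimethylsilyloxy)-3-iodophenyl]-3-methylbut-2-en-1-one | O=C(c1c(O[Si](C)(C)C(C)(C)C)ccc(I)c1O[Si](C)(C)C(C)(C)C)C=C(C)C
F6 | step 6 | 4-O-tert-butyldimethylsilyl ether of brosimacutin G | CC(C)(O)[C@H]1Oc2ccc(C(=O)/C=C/c3ccc(O)cc3)c(O[Si](C)(C)C(C)(C)C)c2[C@@H]1O
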